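**Retrosynthetic overview**
- The target comes from a 6‑allyl dihalo‑oxane by Z‑selective enyne cross‑metathesis and desilylation (C3=C4).
- C7–Cl and C9–Br come from SN2 inversions of equatorial alcohols; both oxygens derive from the enone of a cis‑2,6‑dihydropyranone (β‑borylation gives C7–O, C=O reduction gives C9–O).
- The oxane is the only ring: Achmatowicz ring expansion of a 2,5‑disubstituted furyl carbinol, then Kishi reduction to set the 2,6‑cis relationship.
- The furyl carbinol comes from Noyori transfer hydrogenation of a ketone made by Friedel–Crafts acylation of 2‑allylfuran.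
- Key step: C11–C12 and C13–Br are made together by bromine‑atom‑transfer radical addition of bromoacetic acid to but‑1‑yne, which fixes the 12E bromoalkene.

Assumption: locants C1–C15 are those of the target chain (C1≡C2–C3=C4–C5–C6(O)–C7(Cl)–C8–C9(Br)–C10(O)–C11–C12=C13(Br)–C14–C15); minor E/Z or diastereomers are removed by chromatography where they arise, and the gases (but‑1‑yne, vinyl bromide) are handled condensed or in solution in sealed vessels.

**Route**

Step 1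
Reactants: 1 bromoacetic acid; 2 but-1-yne
Product: 3 (3E)-4-bromohex-3-enoic acid
Conditions: fac‑Ir(ppy)3 (1 mol %), 2 (5 equiv), MeCN, blue LEDs, sealed tube, 20 °C
Reagents that add atoms: none
Why: Kharasch‑type atom‑transfer radical addition: the electrophilic carboxymethyl radical adds to the terminal alkyne carbon and the bent α‑ethylvinyl radical takes Br from 1 anti to the new CH2CO2H group, so C11–C12 and C13–Br form in one chain step with Br trans to C11 (3E expected about 4:1).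

Step 2
Reactants: 4 furan; 5 3-bromoprop-1-ene
Product: 7 2-(prop-2-en-1-yl)furan, via furan-2-yllithium 6 (not isolated)
Conditions: n‑BuLi, THF, −78 → 0 °C; then 5, −78 °C → rt
Reagents that add atoms: none
Why: α‑lithiation of furan followed by SN2 allylation of the 2‑furyl anion gives the C6 side‑chain handle.

Step 3
Reactants: 3 (3E)-4-bromohex-3-enoic acid; 7 2-(prop-2-en-1-yl)furan
Product: 9 (3E)-4-bromo-1-[5-(prop-2-en-1-yl)furan-2-yl]hex-3-en-1-one, via mixed anhydride 8 (not isolated)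
Conditions: TFAA, CH2Cl2, 0 °C; then 7, 0 °C → rt
Reagents that add atoms: none
Why: Friedel–Crafts acylation by the mixed trifluoroacetic anhydride at the free α‑position of the 2‑alkylfuran; the base‑free medium should keep the β,γ‑bromoalkene out of conjugation.

Step 4
Reactants: 9 (3E)-4-bromo-1-[5-(prop-2-en-1-yl)furan-2-yl]hex-3-en-1-one
Product: 10 (1R,3E)-4-bromo-1-[5-(prop-2-en-1-yl)furan-2-yl]hex-3-en-1-ol
Conditions: RuCl(p‑cymene)[(R,R)‑TsDPEN] (1 mol %), HCO2H/Et3N (5:2), CH2Cl2, rt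
Reagents that add atoms: none
Why: Noyori asymmetric transfer hydrogenation with the furyl ring in the aryl role delivers hydride to one carbonyl face and sets C10 as R; isolated alkenes and the vinyl bromide are not reduced.

Step 5
Reactants: 10 (1R,3E)-4-bromo-1-[5-(prop-2-en-1-yl)furan-2-yl]hex-3-en-1-ol
Product: 12 (2R)-2-[(2E)-3-bromopent-2-en-1-yl]-6-hydroxy-6-(prop-2-en-1-yl)-2H-pyran-3(6H)-one, via enedione 11 (not isolated)
Conditions: NBS, NaHCO3, NaOAc, THF/H2O (4:1), 0 °C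
Reagents that add atoms: water, O
Why: Achmatowicz oxidative ring expansion: the electron‑rich furan is oxidised far faster than the terminal alkene or vinyl bromide, the (Z)‑enedione closes to the hemiketal, C10 is untouched and the C6 anomer mixture is irrelevant.

Step 6
Reactants: 12 (2R)-2-[(2E)-3-bromopent-2-en-1-yl]-6-hydroxy-6-(prop-2-en-1-yl)-2H-pyran-3(6H)-one
Product: 13 (2R,6S)-2-[(2E)-3-bromopent-2-en-1-yl]-6-(prop-2-en-1-yl)-2H-pyran-3(6H)-one
Conditions: Et3SiH, TFA, CH2Cl2, −40 → 0 °C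
Reagents that add atoms: none
Why: Kishi‑type reductive deoxygenation: the hemiketal ionises to the oxocarbenium ion and silane hydride adds axially, placing the allyl group equatorial and cis to the C10 chain (C6 = S).

Step 7
Reactants: 13 (2R,6S)-2-[(2E)-3-bromopent-2-en-1-yl]-6-(prop-2-en-1-yl)-2H-pyran-3(6H)-one
Product: 15 (2R,3S,5R,6S)-2-[(2E)-3-bromopent-2-en-1-yl]-6-(prop-2-en-1-yl)-5-(4,4,5,5-tetramethyl-1,3,2-dioxaborolan-2-yl)oxan-3-ol, via boryl ketone 14 (not isolated)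
Conditions: CuCl (5 mol %), DPEphos, NaOt‑Bu (10 mol %), B2pin2, MeOH, THF, 0 °C → rt; then NaBH4, MeOH, −40 °C
Reagents that add atoms: bis(pinacolato)diboron, CC1(C)OB(OC1(C)C)B1OC(C)(C)C(C)(C)O1
Why: Copper‑catalysed conjugate borylation adds boron to C7 anti to the adjacent allyl group (any C10 epimerisation returns to the cis ketone), then NaBH4 attacks the C9 ketone axially to give the equatorial alcohol trans to the C10 chain.

Step 8
Reactants: 15 (2R,3S,5R,6S)-2-[(2E)-3-bromopent-2-en-1-yl]-6-(prop-2-en-1-yl)-5-(4,4,5,5-tetramethyl-1,3,2-dioxaborolan-2-yl)oxan-3-ol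
Product: 16 2-[(2S,3R,5R,6R)-5-bromo-6-[(2E)-3-bromopent-2-en-1-yl]-2-(prop-2-en-1-yl)oxan-3-yl]-4,4,5,5-tetramethyl-1,3,2-dioxaborolane
Conditions: CBr4, (n‑Oct)3P, toluene, 70 °C
Reagents that add atoms: carbon tetrabromide, BrC(Br)(Br)Br
Why: Appel/Hooz bromination: the alkoxyphosphonium is displaced by bromide with SN2 inversion, giving axial C9–Br cis to the C10 chain while the boronate masks the second oxygen and no syn‑axial group blocks the attack.

Step 9
Reactants: 16 2-[(2S,3R,5R,6R)-5-bromo-6-[(2E)-3-bromopent-2-en-1-yl]-2-(prop-2-en-1-yl)oxan-3-yl]-4,4,5,5-tetramethyl-1,3,2-dioxaborolane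
Product: 17 (2S,3R,5R,6R)-5-bromo-6-[(2E)-3-bromopent-2-en-1-yl]-2-(prop-2-en-1-yl)oxan-3-ol
Conditions: NaBO3·4H2O, THF/H2O (1:1), rt
Reagents that add atoms: sodium perborate, [Na+].[O-]OB=O
Why: Boronate oxidation by 1,2‑migration from boron to oxygen is stereoretentive, so the C7 alcohol is equatorial and trans to the allyl group; the mild perborate spares the secondary bromide.

Step 10
Reactants: 17 (2S,3R,5R,6R)-5-bromo-6-[(2E)-3-bromopent-2-en-1-yl]-2-(prop-2-en-1-yl)oxan-3-ol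
Product: 18 (2R,3R,5S,6S)-3-bromo-2-[(2E)-3-bromopent-2-en-1-yl]-5-chloro-6-(prop-2-en-1-yl)oxane
Conditions: CCl4, (n‑Oct)3P, toluene, 80 °C
Reagents that add atoms: carbon tetrachloride, ClC(Cl)(Cl)Cl
Why: Appel‑type chlorination with SN2 inversion converts the equatorial C7 alcohol into the axial chloride cis to the C6 chain (C7 = S); E2 is disfavoured for an equatorial leaving group.

Step 11
Reactants: 19 ethynyltrimethylsilane; 20 bromoethene
Product: 21 (but-3-en-1-yn-1-yl)trimethylsilane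
Conditions: Pd(PPh3)4 (2 mol %), CuI (4 mol %), Et2NH, 0 °C → rt
Reagents that add atoms: none
Why: Sonogashira coupling of the terminal alkyne with the vinyl bromide gives the silyl‑capped enyne partner.

Step 12
Reactants: 18 (2R,3R,5S,6S)-3-bromo-2-[(2E)-3-bromopent-2-en-1-yl]-5-chloro-6-(prop-2-en-1-yl)oxane; 21 (but-3-en-1-yn-1-yl)trimethylsilane
Product: 22 (2R,3R,5S,6S)-3-bromo-2-[(2E)-3-bromopent-2-en-1-yl]-5-chloro-6-[(2Z)-5-(trimethylsilyl)pent-2-en-4-yn-1-yl]oxane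
Conditions: Grubbs II (10 mol %), 21 (5 equiv), CH2Cl2, 40 °C
Reagents that add atoms: none
Why: Olefin cross‑metathesis of a terminal alkene with a conjugated silyl enyne is kinetically Z‑selective, so the new C3=C4 bond is formed cis; the trisubstituted vinyl bromide does not engage the catalyst.

Step 13
Reactants: 22 (2R,3R,5S,6S)-3-bromo-2-[(2E)-3-bromopent-2-en-1-yl]-5-chloro-6-[(2Z)-5-(trimethylsilyl)pent-2-en-4-yn-1-yl]oxane
Product: 23 (2R,3R,5S,6S)-3-bromo-2-[(2E)-3-bromopent-2-en-1-yl]-5-chloro-6-[(2Z)-pent-2-en-4-yn-1-yl]oxane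
Conditions: K2CO3 (0.2 equiv), MeOH, 0 °C
Reagents that add atoms: none
Why: Methoxide‑mediated protiodesilylation of the alkynylsilane frees the terminal alkyne under conditions too mild to eliminate the secondary halides.

**Compound list**
1 | bromoacetic acid | OC(=O)CBr | starting material
2 | but-1-yne | CCC#C | starting material
3 | (3E)-4-bromohex-3-enoic acid | OC(=O)C/C=C(/Br)CC | intermediate
4 | furan | c1ccoc1 | starting material
5 | 3-bromoprop-1-ene (allyl bromide) | C=CCBr | starting material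
6 | furan-2-yllithium | [Li]c1ccco1 | intermediate
7 | 2-(prop-2-en-1-yl)furan | C=CCc1ccco1 | intermediate
8 | (3E)-4-bromohex-3-enoic trifluoroacetic anhydride | FC(F)(F)C(=O)OC(=O)C/C=C(/Br)CC | intermediate
9 | (3E)-4-bromo-1-[5-(prop-2-en-1-yl)furan-2-yl]hex-3-en-1-one | C=CCc1ccc(o1)C(=O)C/C=C(/Br)CC | intermediate
10 | (1R,3E)-4-bromo-1-[5-(prop-2-en-1-yl)furan-2-yl]hex-3-en-1-ol | C=CCc1ccc(o1)[C@H](O)C/C=C(/Br)CC | intermediate
11 | (5Z,8R,10E)-11-bromo-8-hydroxytrideca-1,5,10-triene-4,7-dione | C=CCC(=O)/C=C\C(=O)[C@H](O)C/C=C(/Br)CC | intermediate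
12 | (2R)-2-[(2E)-3-bromopent-2-en-1-yl]-6-hydroxy-6-(prop-2-en-1-yl)-2H-pyran-3(6H)-one (both C6 epimers) | C=CCC1(O)O[C@H](C/C=C(/Br)CC)C(=O)C=C1 | intermediate
13 | (2R,6S)-2-[(2E)-3-bromopent-2-en-1-yl]-6-(prop-2-en-1-yl)-2H-pyran-3(6H)-one | C=CC[C@@H]1O[C@H](C/C=C(/Br)CC)C(=O)C=C1 | intermediate
14 | (2R,5R,6S)-2-[(2E)-3-bromopent-2-en-1-yl]-6-(prop-2-en-1-yl)-5-(4,4,5,5-tetramethyl-1,3,2-dioxaborolan-2-yl)oxan-3-one | C=CC[C@@H]1O[C@H](C/C=C(/Br)CC)C(=O)C[C@H]1B2OC(C)(C)C(C)(C)O2 | intermediate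
15 | (2R,3S,5R,6S)-2-[(2E)-3-bromopent-2-en-1-yl]-6-(prop-2-en-1-yl)-5-(4,4,5,5-tetramethyl-1,3,2-dioxaborolan-2-yl)oxan-3-ol | C=CC[C@@H]1O[C@H](C/C=C(/Br)CC)[C@@H](O)C[C@H]1B2OC(C)(C)C(C)(C)O2 | intermediate
16 | 2-[(2S,3R,5R,6R)-5-bromo-6-[(2E)-3-bromopent-2-en-1-yl]-2-(prop-2-en-1-yl)oxan-3-yl]-4,4,5,5-tetramethyl-1,3,2-dioxaborolane | C=CC[C@@H]1O[C@H](C/C=C(/Br)CC)[C@H](Br)C[C@H]1B2OC(C)(C)C(C)(C)O2 | intermediate
17 | (2S,3R,5R,6R)-5-bromo-6-[(2E)-3-bromopent-2-en-1-yl]-2-(prop-2-en-1-yl)oxan-3-ol | C=CC[C@@H]1O[C@H](C/C=C(/Br)CC)[C@H](Br)C[C@H]1O | intermediate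
18 | (2R,3R,5S,6S)-3-bromo-2-[(2E)-3-bromopent-2-en-1-yl]-5-chloro-6-(prop-2-en-1-yl)oxane | C=CC[C@@H]1O[C@H](C/C=C(/Br)CC)[C@H](Br)C[C@@H]1Cl | intermediate
19 | ethynyltrimethylsilane | C#C[Si](C)(C)C | starting material
20 | bromoethene (vinyl bromide) | C=CBr | starting material
21 | (but-3-en-1-yn-1-yl)trimethylsilane | C=CC#C[Si](C)(C)C | intermediate
22 | (2R,3R,5S,6S)-3-bromo-2-[(2E)-3-bromopent-2-en-1-yl]-5-chloro-6-[(2Z)-5-(trimethylsilyl)pent-2-en-4-yn-1-yl]oxane | C[Si](C)(C)C#C/C=C\C[C@@H]1O[C@H](C/C=C(/Br)CC)[C@H](Br)C[C@@H]1Cl | intermediate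
23 | (2R,3R,5S,6S)-3-bromo-2-[(2E)-3-bromopent-2-en-1-yl]-5-chloro-6-[(2Z)-pent-2-en-4-yn-1-yl]oxane | C#C/C=C\C[C@@H]1O[C@H](C/C=C(/Br)CC)[C@H](Br)C[C@@H]1Cl | target

**Step count**
Total steps: 13. Longest linear sequence: 11 (steps 1, 3–10, 12, 13; the chain from furan through step 2 is equally long).

**Three steps most likely to fail, with fallbacks**

Step 1 (atom‑transfer radical addition). The risks are a short radical chain with the gaseous alkyne and an E:Z ratio too low to be useful. The fallback makes the bromoalkene without radicals; it sets out from but‑1‑yne 2 and comes back to the route at acid 3. Anti addition of IBr to 2 (CH2Cl2, −78 °C) gives (1E)-2-bromo-1-iodobut-1-ene F1. Chemoselective Pd‑catalysed Negishi coupling of its C–I bond with commercial (2‑ethoxy‑2‑oxoethyl)zinc bromide (Pd(PPh3)4, THF, rt) proceeds with retention and gives ethyl (3E)-4-bromohex-3-enoate F2. Saponification (LiOH, THF/H2O) returns 3.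

Step 10 (chlorination). Chloride must enter axially, syn to the axial C9 bromide, so substitution may be slow and elimination may compete. The fallback reverses the order of halogen introduction so that the first displacement has no syn‑axial neighbour and the crowded one is done by the softer bromide; it sets out from 15 and comes back at 18. Silylation (TESCl, imidazole, CH2Cl2) gives triethyl({(2R,3S,5R,6S)-2-[(2E)-3-bromopent-2-en-1-yl]-6-(prop-2-en-1-yl)-5-(4,4,5,5-tetramethyl-1,3,2-dioxaborolan-2-yl)oxan-3-yl}oxy)silane F3. Perborate oxidation gives (2S,3R,5S,6R)-6-[(2E)-3-bromopent-2-en-1-yl]-2-(prop-2-en-1-yl)-5-[(triethylsilyl)oxy]oxan-3-ol F4. CCl4/(n‑Oct)3P then gives triethyl({(2R,3S,5S,6S)-2-[(2E)-3-bromopent-2-en-1-yl]-5-chloro-6-(prop-2-en-1-yl)oxan-3-yl}oxy)silane F5. HF·pyridine releases (2R,3S,5S,6S)-2-[(2E)-3-bromopent-2-en-1-yl]-5-chloro-6-(prop-2-en-1-yl)oxan-3-ol F6, and CBr4/(n‑Oct)3P with inversion gives 18.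

Step 12 (enyne cross‑metathesis). The Z:E ratio with the small trimethylsilyl enyne may be modest and the enyne can slow the catalyst. The fallback builds the Z‑enyne by olefination and coupling; it sets out from 18 and comes back at 22. Oxidative cleavage of the terminal alkene only (OsO4 cat., NaIO4, 2,6‑lutidine, dioxane/H2O) gives 2-[(2S,3S,5R,6R)-5-bromo-6-[(2E)-3-bromopent-2-en-1-yl]-3-chlorooxan-2-yl]acetaldehyde F7. Stork–Zhao olefination (Ph3P+CH2I I−, NaHMDS, THF/HMPA, −78 °C) gives (2R,3R,5S,6S)-3-bromo-2-[(2E)-3-bromopent-2-en-1-yl]-5-chloro-6-[(2Z)-3-iodoprop-2-en-1-yl]oxane F8. Sonogashira coupling with ethynyltrimethylsilane 19 (Pd(PPh3)4, CuI, Et2NH) gives 22.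

**Further compounds**
F1 | step 1 | (1E)-2-bromo-1-iodobut-1-ene | I/C=C(/Br)CC
F2 | step 1 | ethyl (3E)-4-bromohex-3-enoate | CCOC(=O)C/C=C(/Br)CC
F3 | step 10 | triethyl({(2R,3S,5R,6S)-2-[(2E)-3-bromopent-2-en-1-yl]-6-(prop-2-en-1-yl)-5-(4,4,5,5-tetramethyl-1,3,2-dioxaborolan-2-yl)oxan-3-yl}oxy)silane | C=CC[C@@H]1O[C@H](C/C=C(/Br)CC)[C@@H](O[Si](CC)(CC)CC)C[C@H]1B2OC(C)(C)C(C)(C)O2
F4 | step 10 | (2S,3R,5S,6R)-6-[(2E)-3-bromopent-2-en-1-yl]-2-(prop-2-en-1-yl)-5-[(triethylsilyl)oxy]oxan-3-ol | C=CC[C@@H]1O[C@H](C/C=C(/Br)CC)[C@@H](O[Si](CC)(CC)CC)C[C@H]1O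
F5 | step 10 | triethyl({(2R,3S,5S,6S)-2-[(2E)-3-bromopent-2-en-1-yl]-5-chloro-6-(prop-2-en-1-yl)oxan-3-yl}oxy)silane | C=CC[C@@H]1O[C@H](C/C=C(/Br)CC)[C@@H](O[Si](CC)(CC)CC)C[C@@H]1Cl
F6 | step 10 | (2R,3S,5S,6S)-2-[(2E)-3-bromopent-2-en-1-yl]-5-chloro-6-(prop-2-en-1-yl)oxan-3-ol | C=CC[C@@H]1O[C@H](C/C=C(/Br)CC)[C@@H](O)C[C@@H]1Cl
F7 | step 12 | 2-[(2S,3S,5R,6R)-5-bromo-6-[(2E)-3-bromopent-2-en-1-yl]-3-chlorooxan-2-yl]acetaldehyde | O=CC[C@@H]1O[C@H](C/C=C(/Br)CC)[C@H](Br)C[C@@H]1Cl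
F8 | step 12 | (2R,3R,5S,6S)-3-bromo-2-[(2E)-3-bromopent-2-en-1-yl]-5-chloro-6-[(2Z)-3-iodoprop-2-en-1-yl]oxane | I/C=C\C[C@@H]1O[C@H](C/C=C(/Br)CC)[C@H](Br)C[C@@H]1Cl
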